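The sixteen-membered lactone ring holds an aldol unit: the C5 ketone, the methyl-bearing C6 and the C7 carbinol. The C6 methyl can be read as the reduced CH2 end of a C5 vinyl ketone. After the C3 silyl ether, C6–C7 is therefore the first bond cut, which gives a seco enone aldehyde whose acidic C4–H and C8–H never meet a strong base.
Further cuts: the C1–O(C15) ester; C11–C12 (B-alkyl Suzuki); C12=C13 (iodo-Wittig), C14–C15 (allylation) and C16=C17 (Wittig); C5–C6 (vinyl Grignard) and C4–CH3 (enolate methylation) on a 3-hydroxyglutarate; C8–C9 (auxiliary alkylation).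
Forward: fragment A (C1–C6 acid, steps 1–7), fragment B (C7–C11 alkene, steps 8–10) and fragment C (C12–C17 thiazolyl vinyl iodide, steps 11–16) are made separately. B and C are joined at C11–C12, the oxirane ring is made on the open chain, A is attached as the C15 ester, and the macrocycle closes in the penultimate step.
Stereochemistry: C3 from lipase desymmetrisation; C4 from chelate-controlled methylation anti to the C3 oxygen; C8 from an oxazolidinone auxiliary; C15 from BINOL–titanium allylation; C12/C13 from reagent-controlled dioxirane epoxidation of the Z-olefin; C6/C7 from a Z-enolate, a closed transition state and the C8 methyl bias in the ring closure.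

Key step: step 22

Remark: atoms carry the macrolide numbering (C1 = lactone carbonyl, C15 = carbinol carbon of the lactone). The C5 carbinol centre made in step 6 is an epimer mixture that is erased in step 21, so it is written without a descriptor.

Step 1
Reactants: 1 diethyl 3-hydroxyglutarate
Product: 2 (3S)-5-ethoxy-3-hydroxy-5-oxopentanoic acid
Conditions: Novozym 435 (immobilised Candida antarctica lipase B), phosphate buffer pH 7, 30 °C
Reagents that add atoms: water, O
Why: Lipase-catalysed desymmetrising hydrolysis of a prochiral diester, in which the enzyme should cleave only the enantiotopic ester arm that leaves the S half-ester, setting C3, while any residual enantiomer is shed as a diastereomer after step 19.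

Step 2
Reactants: 2 (3S)-5-ethoxy-3-hydroxy-5-oxopentanoic acid; 3 iodomethane
Product: 5 (3S,4S)-5-ethoxy-3-hydroxy-4-methyl-5-oxopentanoic acid, via trilithium enolate 4 (not isolated)
Conditions: LiN(i-Pr)2 (3.3 equiv), THF, -78 to -20 °C; MeI (1.1 equiv), -78 to -10 °C; 1 M HCl
Reagents that add atoms: iodomethane (3), CI
Why: Fráter–Seebach alkylation, in which carboxylate and alkoxide form first, the third equivalent of base can only enolise the more acidic ester arm, and the lithium chelate between alkoxide and enolate oxygen exposes the face anti to the C2 side chain, so the new C4 methyl should end up anti to the C3 oxygen (4S).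

Step 3
Reactants: 5 (3S,4S)-5-ethoxy-3-hydroxy-4-methyl-5-oxopentanoic acid
Product: 6 5-tert-butyl 1-ethyl (2S,3S)-3-hydroxy-2-methylpentanedioate
Conditions: tert-butyl 2,2,2-trichloroacetimidate, CH2Cl2–cyclohexane, rt
Reagents that add atoms: tert-butyl 2,2,2-trichloroacetimidate, CC(C)(C)OC(=N)C(Cl)(Cl)Cl
Why: Trichloroacetimidate esterification under neutral conditions, where only the carboxylic acid is acidic enough to protonate the imidate and collect the tert-butyl cation, so the C3 hydroxyl stays free and no stereocentre is touched.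

Step 4
Reactants: 6 5-tert-butyl 1-ethyl (2S,3S)-3-hydroxy-2-methylpentanedioate
Product: 7 5-tert-butyl 1-ethyl (2S,3S)-3-(tert-butyldimethylsilyloxy)-2-methylpentanedioate
Conditions: TBSCl, imidazole, DMF, rt
Reagents that add atoms: tert-butyldimethylsilyl chloride, CC(C)(C)[Si](C)(C)Cl
Why: Imidazole-promoted silylation of a secondary alcohol, mild enough to avoid retro-aldol cleavage, elimination or loss of the tert-butyl ester.

Step 5
Reactants: 7 5-tert-butyl 1-ethyl (2S,3S)-3-(tert-butyldimethylsilyloxy)-2-methylpentanedioate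
Product: 8 tert-butyl (3S,4S)-3-(tert-butyldimethylsilyloxy)-4-methyl-5-oxopentanoate
Conditions: i-Bu2AlH (1.1 equiv), toluene, -78 °C
Reagents that add atoms: none
Why: Partial ester reduction with i-Bu2AlH, in which the ethyl ester forms a tetrahedral aluminate that is stable in the cold and collapses to the aldehyde only on work-up, while the bulky tert-butyl ester is not attacked at this temperature.

Step 6
Reactants: 8 tert-butyl (3S,4S)-3-(tert-butyldimethylsilyloxy)-4-methyl-5-oxopentanoate; 9 vinylmagnesium bromide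
Product: 10 tert-butyl (3S,4R)-3-(tert-butyldimethylsilyloxy)-5-hydroxy-4-methylhept-6-enoate (C5 epimers; C4 unchanged in space)
Conditions: vinylMgBr, THF, -78 °C
Reagents that add atoms: vinylmagnesium bromide (9), C=C[Mg]Br
Why: Grignard 1,2-addition to the aldehyde in the cold is faster than attack on the tert-butyl ester or enolisation at C4, and the new C5 carbinol centre may form as a mixture because it becomes the ketone in step 21.

Step 7
Reactants: 10 tert-butyl (3S,4R)-3-(tert-butyldimethylsilyloxy)-5-hydroxy-4-methylhept-6-enoate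
Product: 12 (3S,4S)-3-(tert-butyldimethylsilyloxy)-4-methyl-5-(triethylsilyloxy)hept-6-enoic acid (C5 epimers), via triethylsilyl ester 11 (not isolated)
Conditions: TESOTf (3.5 equiv), 2,6-lutidine, CH2Cl2, 0 °C to rt; then pH 7 buffer–THF
Reagents that add atoms: triethylsilyl trifluoromethanesulfonate, CC[Si](CC)(CC)OS(=O)(=O)C(F)(F)F
Why: Silyl triflate chemistry does two jobs in one flask, O-silylation of the C5 alcohol and silylative cleavage of the tert-butyl ester with loss of isobutene, and the labile silyl ester is hydrolysed on aqueous work-up while the TBS and TES ethers persist.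

Step 8
Reactants: 13 (4R)-4-benzyl-3-propanoyl-1,3-oxazolidin-2-one; 14 allyl iodide
Product: 16 (4R)-4-benzyl-3-[(2S)-2-methylpent-4-enoyl]-1,3-oxazolidin-2-one, via sodium Z-enolate 15 (not isolated)
Conditions: NaN(SiMe3)2, THF, -78 °C; allyl iodide, -78 to -45 °C
Reagents that add atoms: allyl iodide (14), C=CCI
Why: Evans asymmetric alkylation, in which the chelated sodium Z-enolate is shielded on one face by the benzyl group of the R auxiliary, so allyl iodide should enter from the other face and set C8 as S.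

Step 9
Reactants: 16 (4R)-4-benzyl-3-[(2S)-2-methylpent-4-enoyl]-1,3-oxazolidin-2-one
Product: 17 (2S)-2-methylpent-4-en-1-ol
Conditions: LiBH4, H2O (1 equiv), Et2O, 0 °C
Reagents that add atoms: none
Why: Reductive removal of the auxiliary with LiBH4, which attacks the exocyclic imide carbonyl and does not epimerise C8.

Step 10
Reactants: 17 (2S)-2-methylpent-4-en-1-ol
Product: 18 triethyl{[(2S)-2-methylpent-4-en-1-yl]oxy}silane
Conditions: TESCl, imidazole, CH2Cl2, 0 °C
Reagents that add atoms: chlorotriethylsilane, CC[Si](Cl)(CC)CC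
Why: Routine silylation of a primary alcohol, with TES chosen so that it can later be removed beside the C3 TBS ether.

Step 11
Reactants: 19 2-methyl-1,3-thiazole-4-carbaldehyde; 20 2-(triphenylphosphoranylidene)propanal
Product: 21 (2E)-2-methyl-3-(2-methyl-1,3-thiazol-4-yl)prop-2-enal
Conditions: toluene, 90 °C
Reagents that add atoms: 2-(triphenylphosphoranylidene)propanal (20), CC(C=O)=P(c1ccccc1)(c1ccccc1)c1ccccc1
Why: Wittig olefination with a stabilised ylide, which should give the E-trisubstituted enal (C16=C17).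

Step 12
Reactants: 21 (2E)-2-methyl-3-(2-methyl-1,3-thiazol-4-yl)prop-2-enal; 22 allyltributylstannane
Product: 23 (1E,3S)-2-methyl-1-(2-methyl-1,3-thiazol-4-yl)hexa-1,5-dien-3-ol
Conditions: (S)-BINOL (10 mol %), Ti(Oi-Pr)4 (10 mol %), 4 Å MS, CH2Cl2, -20 °C
Reagents that add atoms: allyltributylstannane (22), C=CC[Sn](CCCC)(CCCC)CCCC
Why: Keck asymmetric allylation, in which the (S)-BINOL–titanium Lewis acid shields one face of the enal carbonyl so that the stannane adds in 1,2-fashion to give the 15S alcohol.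

Step 13
Reactants: 23 (1E,3S)-2-methyl-1-(2-methyl-1,3-thiazol-4-yl)hexa-1,5-dien-3-ol
Product: 24 4-[(1E,3S)-3-(tert-butyldimethylsilyloxy)-2-methylhexa-1,5-dien-1-yl]-2-methyl-1,3-thiazole
Conditions: TBSCl, imidazole, DMF, rt
Reagents that add atoms: tert-butyldimethylsilyl chloride, CC(C)(C)[Si](C)(C)Cl
Why: Standard silylation that masks the C15 hydroxyl, so that the β-oxygenated aldehyde of step 14 survives the basic ylide of step 15.

Step 14
Reactants: 24 4-[(1E,3S)-3-(tert-butyldimethylsilyloxy)-2-methylhexa-1,5-dien-1-yl]-2-methyl-1,3-thiazole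
Product: 26 (3S,4E)-3-(tert-butyldimethylsilyloxy)-4-methyl-5-(2-methyl-1,3-thiazol-4-yl)pent-4-enal, via vicinal diol 25 (not isolated)
Conditions: OsO4 (2 mol %), NMO (1.05 equiv), acetone–H2O, 0 °C; then NaIO4, rt
Reagents that add atoms: N-methylmorpholine N-oxide, C[N+]1([O-])CCOCC1; water, O
Why: Upjohn dihydroxylation followed by periodate glycol cleavage, in which the monosubstituted terminal olefin reacts faster than the trisubstituted, thiazole-conjugated and sterically screened C16=C17 bond when the co-oxidant is limited to one equivalent.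

Step 15
Reactants: 26 (3S,4E)-3-(tert-butyldimethylsilyloxy)-4-methyl-5-(2-methyl-1,3-thiazol-4-yl)pent-4-enal; 27 ethyltriphenylphosphonium iodide
Product: 28 4-[(1E,3S,5Z)-3-(tert-butyldimethylsilyloxy)-6-iodo-2-methylhepta-1,5-dien-1-yl]-2-methyl-1,3-thiazole
Conditions: 27, n-BuLi, THF, 0 °C; I2, -78 °C; NaN(SiMe3)2, -20 °C; then 26, -78 to -20 °C
Reagents that add atoms: ethyltriphenylphosphonium iodide (27), CC[P+](c1ccccc1)(c1ccccc1)c1ccccc1.[I-]; iodine, I-I
Why: Stork–Zhao-type Wittig olefination with the non-stabilised α-iodo ylide, whose kinetically controlled addition should place iodine cis to C14 (Z-vinyl iodide).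

Step 16
Reactants: 28 4-[(1E,3S,5Z)-3-(tert-butyldimethylsilyloxy)-6-iodo-2-methylhepta-1,5-dien-1-yl]-2-methyl-1,3-thiazole
Product: 29 (1E,3S,5Z)-6-iodo-2-methyl-1-(2-methyl-1,3-thiazol-4-yl)hepta-1,5-dien-3-ol
Conditions: HF·pyridine, THF, 0 °C to rt
Reagents that add atoms: none
Why: Fluoride-mediated desilylation that leaves vinyl iodide, olefins and thiazole untouched, and freeing the C15 hydroxyl at this point avoids any later clash with the C7 TES ether.

Step 17
Reactants: 18 triethyl{[(2S)-2-methylpent-4-en-1-yl]oxy}silane; 29 (1E,3S,5Z)-6-iodo-2-methyl-1-(2-methyl-1,3-thiazol-4-yl)hepta-1,5-dien-3-ol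
Product: 31 (1E,3S,5Z,10S)-2,6,10-trimethyl-1-(2-methyl-1,3-thiazol-4-yl)-11-(triethylsilyloxy)undeca-1,5-dien-3-ol, via B-alkyl-9-BBN 30 (not isolated)
Conditions: 18, 9-BBN, THF, rt; then 29, PdCl2(dppf) (10 mol %), AsPh3, Cs2CO3, DMF–H2O, rt
Reagents that add atoms: none
Why: B-alkyl Suzuki–Miyaura coupling, in which 9-BBN hydroborates the terminal olefin at C11 and the alkyl group is transferred to the vinyl iodide with retention of the Z geometry, the free hydroxyl and the TES ether being tolerated.

Step 18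
Reactants: 31 (1E,3S,5Z,10S)-2,6,10-trimethyl-1-(2-methyl-1,3-thiazol-4-yl)-11-(triethylsilyloxy)undeca-1,5-dien-3-ol
Product: 32 (2S,3E)-3-methyl-1-{(2S,3R)-3-methyl-3-[(4S)-4-methyl-5-(triethylsilyloxy)pentyl]oxiran-2-yl}-4-(2-methyl-1,3-thiazol-4-yl)but-3-en-2-ol (C7–C17 epoxy alcohol, 8S,12R,13S,15S)
Conditions: ent-Shi ketone (1,2:4,5-di-O-isopropylidene-β-L-erythro-2,3-hexodiulo-2,6-pyranose, 30 mol %), Oxone (2KHSO5·KHSO4·K2SO4), K2CO3, Bu4NHSO4, Na2B4O7–Na2EDTA buffer, MeCN–CH2(OMe)2–H2O, 0 °C
Reagents that add atoms: potassium peroxymonosulfate (active part of Oxone), [K+].[O-]S(=O)(=O)OO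
Why: Shi asymmetric epoxidation, in which the chiral dioxirane attacks the electron-richer, non-conjugated C12=C13 bond through a spiro transition state whose facial sense is fixed by the position of the single olefinic hydrogen, so the L-series ketone should deliver oxygen to the face that gives 12R,13S.

Step 19
Reactants: 12 (3S,4S)-3-(tert-butyldimethylsilyloxy)-4-methyl-5-(triethylsilyloxy)hept-6-enoic acid; 32 C7–C17 epoxy alcohol
Product: 33 seco ester with C3 OTBS, C5 OTES, C7 OTES and 12,13-epoxide (C3, C4, C8, C12, C13, C15 as in the target; C5 epimers)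
Conditions: EDC·HCl, DMAP (cat.), CH2Cl2, 0 °C to rt
Reagents that add atoms: none
Why: Steglich-type carbodiimide esterification of a secondary allylic alcohol, with retention at C15 because only the O–H bond is broken, all other hydroxyl positions being masked as silyl ethers.

Step 20
Reactants: 33 seco ester with C3 OTBS, C5 OTES, C7 OTES
Product: 34 seco ester 5,7-diol with C3 OTBS and 12,13-epoxide (C5 epimers)
Conditions: HF·pyridine, pyridine, THF, 0 °C
Reagents that add atoms: none
Why: Selective fluoride cleavage of silyl ethers by steric rank, in which the two TES ethers should fall well before the hindered secondary TBS ether, while the pyridine buffer protects the epoxide and slows attack of the freed C5 hydroxyl on the C1 ester.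

Step 21
Reactants: 34 seco ester 5,7-diol
Product: 35 seco enone aldehyde ester (3S,4S,8S,12R,13S,15S; C3 OTBS, C5 vinyl ketone, C7 aldehyde, 12,13-epoxide)
Conditions: Dess–Martin periodinane (3 equiv), NaHCO3, CH2Cl2, 0 °C to rt
Reagents that add atoms: none
Why: Double Dess–Martin oxidation under buffered conditions turns the C5 allylic alcohol into the vinyl ketone (merging the epimers) and the C7 primary alcohol into the aldehyde without enolising C4 or C8.

Step 22
Reactants: 35 seco enone aldehyde ester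
Product: 36 3-O-TBS ether of the target (3S,4S,6R,7S,8S,12R,13S,15S)
Conditions: Rh(cod)2OTf (10–20 mol %), (2-furyl)3P (24–48 mol %), Li2CO3 (20 mol %), H2 (1 atm), CH2Cl2, 25 °C, 35 added by syringe pump to a final 1 mM
Reagents that add atoms: none
Why: Proposed new method: heterolytic activation of H2 on the cationic monovalent rhodium centre, helped by catalytic insoluble Li2CO3, gives a rhodium monohydride that adds to the s-cis C5 vinyl ketone, turning the CH2 terminus into the C6 methyl and leaving a Z(O)-rhodium enolate that binds the tethered C7 aldehyde, forms C6–C7 and is released from the rhodium aldolate by H2. The closest known reactions are the intermolecular syn-selective hydrogen-mediated aldol coupling of vinyl ketones with aldehydes under this catalyst system and rhodium- or copper-hydride reductive aldol cyclisations to five- and six-membered rings, so only the ring size is new. The sixteen-membered lactone ring closes in a 16-(enolendo)-exo-trig mode, and slow addition into a millimolar solution favours it over oligomerisation. C6 (R) and C7 (S) are set together: the Z-enolate in a chair-like Zimmerman–Traxler transition state gives the 6,7-syn pair, and the C8 methyl steers the Z-enolate to the anti-Felkin face of the aldehyde (7,8-anti) because the Felkin alternative suffers a syn-pentane contact with the C6 methyl, while C4 and the strain of the tether may reinforce or erode this bias. The step needs hydride delivery to one of two olefins, which is secured because only the vinyl ketone is monosubstituted, electron-poor and able to adopt the s-cis form, whereas C16=C17 is trisubstituted and the epoxide, ester, aldehyde and silyl ether should not react with this π-acidic phosphine-ligated catalyst. As no amide or alkoxide base is present, C4–H (next to the silyloxy-bearing C3) and C8–H are not removed, so neither epimerisation nor β-elimination is expected.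

Step 23
Reactants: 36 3-O-TBS ether of the target
Product: 37 target macrolide CNP0265054.1
Conditions: HF·pyridine, THF, 0 °C to rt
Reagents that add atoms: none
Why: Fluoride-mediated cleavage of the last silyl ether under mildly acidic conditions that should spare the trisubstituted epoxide and avoid retro-aldol cleavage or epimerisation of the β-hydroxy ketone units.

Compound list
1 | diethyl 3-hydroxyglutarate | CCOC(=O)CC(O)CC(=O)OCC | starting material
2 | (3S)-5-ethoxy-3-hydroxy-5-oxopentanoic acid | OC(=O)C[C@H](O)CC(=O)OCC | intermediate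
3 | iodomethane | CI | starting material
4 | trilithium carboxylate–alkoxide–enolate of 2 | [Li+].[Li+].[Li+].[O-]C(=O)C[C@H]([O-])/C=C(\[O-])OCC | intermediate
5 | (3S,4S)-5-ethoxy-3-hydroxy-4-methyl-5-oxopentanoic acid | OC(=O)C[C@H](O)[C@H](C)C(=O)OCC | intermediate
6 | 5-tert-butyl 1-ethyl (2S,3S)-3-hydroxy-2-methylpentanedioate | CC(C)(C)OC(=O)C[C@H](O)[C@H](C)C(=O)OCC | intermediate
7 | 5-tert-butyl 1-ethyl (2S,3S)-3-(tert-butyldimethylsilyloxy)-2-methylpentanedioate | CC(C)(C)OC(=O)C[C@H](O[Si](C)(C)C(C)(C)C)[C@H](C)C(=O)OCC | intermediate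
8 | tert-butyl (3S,4S)-3-(tert-butyldimethylsilyloxy)-4-methyl-5-oxopentanoate | CC(C)(C)OC(=O)C[C@H](O[Si](C)(C)C(C)(C)C)[C@H](C)C=O | intermediate
9 | vinylmagnesium bromide | C=C[Mg]Br | starting material
10 | tert-butyl (3S,4R)-3-(tert-butyldimethylsilyloxy)-5-hydroxy-4-methylhept-6-enoate (C5 epimers) | CC(C)(C)OC(=O)C[C@H](O[Si](C)(C)C(C)(C)C)[C@H](C)C(O)C=C | intermediate
11 | triethylsilyl (3S,4S)-3-(tert-butyldimethylsilyloxy)-4-methyl-5-(triethylsilyloxy)hept-6-enoate (C5 epimers) | CC[Si](CC)(CC)OC(=O)C[C@H](O[Si](C)(C)C(C)(C)C)[C@H](C)C(O[Si](CC)(CC)CC)C=C | intermediate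
12 | (3S,4S)-3-(tert-butyldimethylsilyloxy)-4-methyl-5-(triethylsilyloxy)hept-6-enoic acid (C5 epimers) | OC(=O)C[C@H](O[Si](C)(C)C(C)(C)C)[C@H](C)C(O[Si](CC)(CC)CC)C=C | intermediate
13 | (4R)-4-benzyl-3-propanoyl-1,3-oxazolidin-2-one | CCC(=O)N1[C@H](Cc2ccccc2)COC1=O | starting material
14 | allyl iodide | C=CCI | starting material
15 | sodium Z-enolate of 13 | [Na+].C/C=C(\[O-])N1[C@H](Cc2ccccc2)COC1=O | intermediate
16 | (4R)-4-benzyl-3-[(2S)-2-methylpent-4-enoyl]-1,3-oxazolidin-2-one | C=CC[C@H](C)C(=O)N1[C@H](Cc2ccccc2)COC1=O | intermediate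
17 | (2S)-2-methylpent-4-en-1-ol | C=CC[C@H](C)CO | intermediate
18 | triethyl{[(2S)-2-methylpent-4-en-1-yl]oxy}silane | C=CC[C@H](C)CO[Si](CC)(CC)CC | intermediate
19 | 2-methyl-1,3-thiazole-4-carbaldehyde | Cc1nc(C=O)cs1 | starting material
20 | 2-(triphenylphosphoranylidene)propanal | CC(C=O)=P(c1ccccc1)(c1ccccc1)c1ccccc1 | starting material
21 | (2E)-2-methyl-3-(2-methyl-1,3-thiazol-4-yl)prop-2-enal | C/C(C=O)=C\c1csc(C)n1 | intermediate
22 | allyltributylstannane | C=CC[Sn](CCCC)(CCCC)CCCC | starting material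
23 | (1E,3S)-2-methyl-1-(2-methyl-1,3-thiazol-4-yl)hexa-1,5-dien-3-ol | C/C(=C\c1csc(C)n1)[C@@H](O)CC=C | intermediate
24 | 4-[(1E,3S)-3-(tert-butyldimethylsilyloxy)-2-methylhexa-1,5-dien-1-yl]-2-methyl-1,3-thiazole | C/C(=C\c1csc(C)n1)[C@@H](O[Si](C)(C)C(C)(C)C)CC=C | intermediate
25 | (4S,5E)-4-(tert-butyldimethylsilyloxy)-5-methyl-6-(2-methyl-1,3-thiazol-4-yl)hex-5-ene-1,2-diol (C2 epimers) | C/C(=C\c1csc(C)n1)[C@@H](O[Si](C)(C)C(C)(C)C)CC(O)CO | intermediate
26 | (3S,4E)-3-(tert-butyldimethylsilyloxy)-4-methyl-5-(2-methyl-1,3-thiazol-4-yl)pent-4-enal | C/C(=C\c1csc(C)n1)[C@@H](O[Si](C)(C)C(C)(C)C)CC=O | intermediate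
27 | ethyltriphenylphosphonium iodide | CC[P+](c1ccccc1)(c1ccccc1)c1ccccc1.[I-] | starting material
28 | 4-[(1E,3S,5Z)-3-(tert-butyldimethylsilyloxy)-6-iodo-2-methylhepta-1,5-dien-1-yl]-2-methyl-1,3-thiazole | C/C(=C\c1csc(C)n1)[C@@H](O[Si](C)(C)C(C)(C)C)C/C=C(\I)C | intermediate
29 | (1E,3S,5Z)-6-iodo-2-methyl-1-(2-methyl-1,3-thiazol-4-yl)hepta-1,5-dien-3-ol | C/C(=C\c1csc(C)n1)[C@@H](O)C/C=C(\I)C | intermediate
30 | 9-[(4S)-4-methyl-5-(triethylsilyloxy)pentyl]-9-borabicyclo[3.3.1]nonane | CC[Si](CC)(CC)OC[C@@H](C)CCCB1C2CCCC1CCC2 | intermediate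
31 | (1E,3S,5Z,10S)-2,6,10-trimethyl-1-(2-methyl-1,3-thiazol-4-yl)-11-(triethylsilyloxy)undeca-1,5-dien-3-ol | C/C(=C\c1csc(C)n1)[C@@H](O)C/C=C(\CCC[C@H](C)CO[Si](CC)(CC)CC)C | intermediate
32 | C7–C17 epoxy alcohol (8S,12R,13S,15S), C7 OTES | C/C(=C\c1csc(C)n1)[C@@H](O)C[C@@H]1O[C@]1(C)CCC[C@H](C)CO[Si](CC)(CC)CC | intermediate
33 | seco ester, C3 OTBS, C5 OTES, C7 OTES, 12,13-epoxide (C5 epimers) | C/C(=C\c1csc(C)n1)[C@@H](OC(=O)C[C@H](O[Si](C)(C)C(C)(C)C)[C@H](C)C(O[Si](CC)(CC)CC)C=C)C[C@@H]1O[C@]1(C)CCC[C@H](C)CO[Si](CC)(CC)CC | intermediate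
34 | seco ester 5,7-diol, C3 OTBS, 12,13-epoxide (C5 epimers) | C/C(=C\c1csc(C)n1)[C@@H](OC(=O)C[C@H](O[Si](C)(C)C(C)(C)C)[C@H](C)C(O)C=C)C[C@@H]1O[C@]1(C)CCC[C@H](C)CO | intermediate
35 | seco enone aldehyde ester, C3 OTBS, 12,13-epoxide | C/C(=C\c1csc(C)n1)[C@@H](OC(=O)C[C@H](O[Si](C)(C)C(C)(C)C)[C@H](C)C(=O)C=C)C[C@@H]1O[C@]1(C)CCC[C@H](C)C=O | intermediate
36 | 3-O-TBS ether of the target | C/C(=C\c1csc(C)n1)[C@@H]1C[C@@H]2O[C@]2(C)CCC[C@H](C)[C@H](O)[C@@H](C)C(=O)[C@@H](C)[C@@H](O[Si](C)(C)C(C)(C)C)CC(=O)O1 | intermediate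
37 | CNP0265054.1 (3S,4S,6R,7S,8S,12R,13S,15S) | C/C(=C\c1csc(C)n1)[C@@H]1C[C@@H]2O[C@]2(C)CCC[C@H](C)[C@H](O)[C@@H](C)C(=O)[C@@H](C)[C@@H](O)CC(=O)O1 | target

Total step count: 23. Longest linear sequence: 13 steps (steps 11–23, from 19).

Steps most likely to fail

Step 22. Several processes may compete with ring closure.
- The rhodium enolate may be hydrogenolysed to the saturated ethyl ketone faster than the ring closes.
- Intermolecular aldol addition may lead to oligomers.
- The thiazole nitrogen may bind and slow the catalyst.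
- The facial selectivity at C7 may be poor.

The fallback keeps the base-free hydrogen-mediated formation of C6–C7 but runs it between two molecules, the form in which it is known, and closes the ring at the ester. It sets out from 10 and 32 and comes back at 37.
- Dess–Martin oxidation of 10 gives the vinyl ketone tert-butyl ester F1.
- HF·pyridine–pyridine frees 32 to the epoxy diol F2.
- The primary alcohol of F2 is oxidised selectively with TEMPO and PhI(OAc)2 to the hydroxy aldehyde F3.
- F1 and F3 are coupled with Rh(cod)2OTf, (2-furyl)3P, Li2CO3 and H2 at ordinary concentration to the syn aldol tert-butyl ester F4.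
- Excess TBSOTf with 2,6-lutidine gives the persilylated silyl ester F5.
- K2CO3 in MeOH–H2O gives the tris-TBS acid F6.
- Bu4NF removes the allylic C15 silyl ether to give the 15-hydroxy acid F7.
- 2,4,6-Trichlorobenzoyl chloride and Et3N give the mixed anhydride F8.
- Slow addition of F8 to DMAP in toluene (Yamaguchi macrolactonisation) gives the 3,7-bis-TBS macrolide F9.
- HF·pyridine then gives 37.

Step 18. The facial selectivity on the Z-trisubstituted olefin may be poor. Oxidation may also occur at C16=C17 or at the thiazole, and the free C15 hydroxyl may open the new epoxide. The fallback moves the epoxidation to the very end, where the folded macrocycle rather than a reagent selects the face. It sets out from 31 and 12 and comes back at 37.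
- EDC·HCl and DMAP give the olefinic seco ester F10.
- HF·pyridine–pyridine gives the olefinic 5,7-diol F11.
- Dess–Martin periodinane gives the olefinic enone aldehyde F12.
- The conditions of step 22 give the 12,13-olefinic 3-O-TBS macrolide F13.
- HF·pyridine gives the 12,13-olefinic dihydroxy macrolide F14.
- Dimethyldioxirane in CH2Cl2–acetone at -50 °C epoxidises the electron-richer C12=C13 bond to give 37.

Step 2. The triply lithiated species may form incompletely or precipitate, the carboxylate arm may be enolised in part, and the carboxylate may be O-methylated. The fallback reverses the order of alkylation and enzymatic differentiation. It sets out from 1 and comes back at 5.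
- Diester 1 is converted with LiN(i-Pr)2 (2.2 equiv) into the ordinary dilithium alkoxide enolate F15.
- F15 is methylated with MeI to the racemic anti diethyl 3-hydroxy-2-methylglutarate F16.
- F16 is submitted to a kinetic resolution with the lipase of step 1.
- In the (2S,3S) enantiomer the unbranched ester arm sits where the enzyme cleaves 1. In the mirror image that site holds the hindered α-methyl ester, so hydrolysis should stop at 5, which is separated from the unreacted diester by extraction with base.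

Further compounds
F1 | step 22 | tert-butyl (3S,4S)-3-(tert-butyldimethylsilyloxy)-4-methyl-5-oxohept-6-enoate | CC(C)(C)OC(=O)C[C@H](O[Si](C)(C)C(C)(C)C)[C@H](C)C(=O)C=C
F2 | step 22 | C7–C17 epoxy 7,15-diol | C/C(=C\c1csc(C)n1)[C@@H](O)C[C@@H]1O[C@]1(C)CCC[C@H](C)CO
F3 | step 22 | C7–C17 epoxy 15-hydroxy aldehyde | C/C(=C\c1csc(C)n1)[C@@H](O)C[C@@H]1O[C@]1(C)CCC[C@H](C)C=O
F4 | step 22 | open-chain syn aldol tert-butyl ester, C3 OTBS, 7,15-diol | C/C(=C\c1csc(C)n1)[C@@H](O)C[C@@H]1O[C@]1(C)CCC[C@H](C)[C@H](O)[C@@H](C)C(=O)[C@@H](C)[C@@H](O[Si](C)(C)C(C)(C)C)CC(=O)OC(C)(C)C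
F5 | step 22 | 3,7,15-tris-TBS ether TBS ester | C/C(=C\c1csc(C)n1)[C@@H](O[Si](C)(C)C(C)(C)C)C[C@@H]1O[C@]1(C)CCC[C@H](C)[C@H](O[Si](C)(C)C(C)(C)C)[C@@H](C)C(=O)[C@@H](C)[C@@H](O[Si](C)(C)C(C)(C)C)CC(=O)O[Si](C)(C)C(C)(C)C
F6 | step 22 | 3,7,15-tris-TBS seco acid | C/C(=C\c1csc(C)n1)[C@@H](O[Si](C)(C)C(C)(C)C)C[C@@H]1O[C@]1(C)CCC[C@H](C)[C@H](O[Si](C)(C)C(C)(C)C)[C@@H](C)C(=O)[C@@H](C)[C@@H](O[Si](C)(C)C(C)(C)C)CC(=O)O
F7 | step 22 | 3,7-bis-TBS 15-hydroxy seco acid | C/C(=C\c1csc(C)n1)[C@@H](O)C[C@@H]1O[C@]1(C)CCC[C@H](C)[C@H](O[Si](C)(C)C(C)(C)C)[C@@H](C)C(=O)[C@@H](C)[C@@H](O[Si](C)(C)C(C)(C)C)CC(=O)O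
F8 | step 22 | mixed 2,4,6-trichlorobenzoic anhydride of F7 | C/C(=C\c1csc(C)n1)[C@@H](O)C[C@@H]1O[C@]1(C)CCC[C@H](C)[C@H](O[Si](C)(C)C(C)(C)C)[C@@H](C)C(=O)[C@@H](C)[C@@H](O[Si](C)(C)C(C)(C)C)CC(=O)OC(=O)c1c(Cl)cc(Cl)cc1Cl
F9 | step 22 | 3,7-bis-TBS ether of the target | C/C(=C\c1csc(C)n1)[C@@H]1C[C@@H]2O[C@]2(C)CCC[C@H](C)[C@H](O[Si](C)(C)C(C)(C)C)[C@@H](C)C(=O)[C@@H](C)[C@@H](O[Si](C)(C)C(C)(C)C)CC(=O)O1
F10 | step 18 | olefinic seco ester, C3 OTBS, C5 OTES, C7 OTES (C5 epimers) | C/C(=C\c1csc(C)n1)[C@@H](OC(=O)C[C@H](O[Si](C)(C)C(C)(C)C)[C@H](C)C(O[Si](CC)(CC)CC)C=C)C/C=C(\CCC[C@H](C)CO[Si](CC)(CC)CC)C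
F11 | step 18 | olefinic seco ester 5,7-diol (C5 epimers) | C/C(=C\c1csc(C)n1)[C@@H](OC(=O)C[C@H](O[Si](C)(C)C(C)(C)C)[C@H](C)C(O)C=C)C/C=C(\CCC[C@H](C)CO)C
F12 | step 18 | olefinic seco enone aldehyde ester | C/C(=C\c1csc(C)n1)[C@@H](OC(=O)C[C@H](O[Si](C)(C)C(C)(C)C)[C@H](C)C(=O)C=C)C/C=C(\CCC[C@H](C)C=O)C
F13 | step 18 | (12Z)-12,13-olefinic 3-O-TBS macrolide | C/C(=C\c1csc(C)n1)[C@@H]1C/C=C(/C)CCC[C@H](C)[C@H](O)[C@@H](C)C(=O)[C@@H](C)[C@@H](O[Si](C)(C)C(C)(C)C)CC(=O)O1
F14 | step 18 | (12Z)-12,13-olefinic 3,7-dihydroxy macrolide | C/C(=C\c1csc(C)n1)[C@@H]1C/C=C(/C)CCC[C@H](C)[C@H](O)[C@@H](C)C(=O)[C@@H](C)[C@@H](O)CC(=O)O1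
F15 | step 2 | dilithium alkoxide enolate of 1 (racemic) | [Li+].[Li+].CCOC(=O)CC([O-])/C=C(\[O-])OCC
F16 | step 2 | racemic anti diethyl 3-hydroxy-2-methylpentanedioate (both enantiomers written) | CCOC(=O)C[C@H](O)[C@H](C)C(=O)OCC.CCOC(=O)C[C@@H](O)[C@@H](C)C(=O)OCC
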